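The molecule is cut at the bond between the ethylene linker and the sp2 carbon of ring C, giving a ring A/B vinyl acetate and a ring C/D enol triflate for a B-alkyl Suzuki union. The plan rests on ring C: its CH2 group, flanked by the carbinol CH(OH) and the C/D fusion CH, together with that fusion carbon, is traced back to a C=C bond allylic to the carbinol. Ring-closing metathesis forms this bond and the seven-membered ring in one operation; the free hydroxyl then directs hydrogenation to the cis fusion. The precursor is a syn-aldol vinyl carbinol tied through a gem-dimethyl ketone to a silyl-protected 2-methylenecyclopentanol.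

Key step: step 9

Assumption: (R)-dehydrolinalool (1) is taken as a purchasable, enantioenriched material. Rings C/D carry azulene numbering (C1 tertiary carbinol, C3a and C8a fusion carbons, C5 linker-bearing carbon, C7 secondary carbinol, C8 ring CH2) and rings A/B carry 1-benzoxepine numbering. Steps 1–12 build rings C/D, steps 13–20 build rings A/B, and steps 21–22 join and finish.

Step 1
Reactants: 1 (R)-dehydrolinalool, (3R)-3,7-dimethyloct-6-en-1-yn-3-ol
Product: 2 (3R)-3,7-dimethyl-3-(triethylsilyloxy)oct-6-en-1-yne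
Conditions: Et3SiOTf, 2,6-lutidine, CH2Cl2, 0 °C
Reagents that add atoms: triethylsilyl trifluoromethanesulfonate, CC[Si](CC)(CC)OS(=O)(=O)C(F)(F)F
Why: O-silylation of the tertiary propargylic alcohol with a silyl triflate and a hindered pyridine base is routine, leaves the stereocentre (the future C1 of ring D) untouched and masks the hydroxyl for the organometallic steps ahead.

Step 2
Reactants: 2 (3R)-3,7-dimethyl-3-(triethylsilyloxy)oct-6-en-1-yne
Product: 3 methyl (3R)-3,7-dimethyl-2-methylidene-3-(triethylsilyloxy)oct-6-enoate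
Conditions: Pd(OAc)2 (cat.), 2-(diphenylphosphino)pyridine, MeSO3H (cat., less than the ligand), CO (20 bar), MeOH/THF, 50 °C
Reagents that add atoms: carbon monoxide, [C-]#[O+]; methanol, CO
Why: Markovnikov hydroesterification (alkyne methoxycarbonylation) with the palladium/pyridylphosphine/acid system should place CO2Me on the internal alkyne carbon to give the 2-substituted acrylate, the acid being kept below the ligand loading so that the medium stays buffered and the silyl ether survives.

Step 3
Reactants: 3 methyl (3R)-3,7-dimethyl-2-methylidene-3-(triethylsilyloxy)oct-6-enoate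
Product: 4 methyl (5R)-5-methyl-5-(triethylsilyloxy)cyclopent-1-ene-1-carboxylate
Conditions: second-generation Grubbs catalyst (cat.), toluene, 80 °C
Reagents that add atoms: none
Why: Ring-closing metathesis of the acrylate methylene with the prenyl olefin is a favourable five-membered closure driven by loss of volatile isobutene and does not touch the quaternary stereocentre.

Step 4
Reactants: 4 methyl (5R)-5-methyl-5-(triethylsilyloxy)cyclopent-1-ene-1-carboxylate
Product: 5 [(5R)-5-methyl-5-(triethylsilyloxy)cyclopent-1-en-1-yl]methanol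
Conditions: iBu2AlH, CH2Cl2, −78 °C; aq. potassium sodium tartrate
Reagents that add atoms: none
Why: 1,2-Reduction of the conjugated ester with a dialkylaluminium hydride at low temperature gives the allylic alcohol without touching the ring olefin or the silyl ether.

Step 5
Reactants: 5 [(5R)-5-methyl-5-(triethylsilyloxy)cyclopent-1-en-1-yl]methanol; 6 isobutyryl chloride
Product: 7 [(5R)-5-methyl-5-(triethylsilyloxy)cyclopent-1-en-1-yl]methyl 2-methylpropanoate
Conditions: Et3N, DMAP (cat.), CH2Cl2, 0 °C
Reagents that add atoms: none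
Why: DMAP-catalysed O-acylation of a primary allylic alcohol with an acid chloride is a standard esterification.

Step 6
Reactants: 7 [(5R)-5-methyl-5-(triethylsilyloxy)cyclopent-1-en-1-yl]methyl 2-methylpropanoate
Product: 10 2-methyl-2-[(1R,3R)-3-methyl-2-methylidene-3-(triethylsilyloxy)cyclopentyl]propanoic acid, via silyl ketene acetal 8 (not isolated), via trimethylsilyl ester 9 (not isolated)
Conditions: LiN(iPr)2, THF, −78 °C; Me3SiCl, −78 → 65 °C; pH 5 aqueous work-up
Reagents that add atoms: none
Why: Ireland–Claisen rearrangement, in which the ketene acetal (no E/Z issue, two equal methyl groups) undergoes a [3,3] shift that joins the new quaternary carbon to the ring CH and moves the olefin into the exocyclic position, the chain being delivered to the ring face opposite the bulky triethylsilyloxy group (syn to the methyl group), which sets the future C3a.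

Step 7
Reactants: 10 2-methyl-2-[(1R,3R)-3-methyl-2-methylidene-3-(triethylsilyloxy)cyclopentyl]propanoic acid
Product: 11 2-methyl-2-[(1R,3R)-3-methyl-2-methylidene-3-(triethylsilyloxy)cyclopentyl]pentan-3-one
Conditions: EtLi (3 equiv), Et2O, −78 → 0 °C; inverse quench into aq. NH4Cl
Reagents that add atoms: ethyllithium, [Li]CC
Why: Ketone synthesis by addition of an alkyllithium to the lithium carboxylate stops at the dilithium gem-diolate, which the neopentyl environment keeps from collapsing before the quench, so that hydrolysis gives the ethyl ketone directly.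

Step 8
Reactants: 11 2-methyl-2-[(1R,3R)-3-methyl-2-methylidene-3-(triethylsilyloxy)cyclopentyl]pentan-3-one; 12 acrolein
Product: 15 (4S,5R)-5-hydroxy-2,4-dimethyl-2-[(1R,3R)-3-methyl-2-methylidene-3-(triethylsilyloxy)cyclopentyl]hept-6-en-3-one, via Z-enol borinate 13 (not isolated), via boron aldolate 14 (not isolated)
Conditions: (−)-Ipc2BOTf [ligands from (+)-α-pinene], iPr2NEt, CH2Cl2, −78 → 0 °C; 12, −78 → −20 °C; H2O2, MeOH, pH 7 buffer, 0 °C
Reagents that add atoms: none
Why: Boron-mediated syn-aldol reaction in which the only enolisable side gives the Z-enol diisopinocampheylborinate, which should add through a chair Zimmerman–Traxler transition state to the Si face of acrolein under control of the boron ligands (the antipodal reagent is equally accessible), setting the carbinol carbon (R, future C7) and the temporary methyl-bearing carbon (S).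

Step 9
Reactants: 15 (4S,5R)-5-hydroxy-2,4-dimethyl-2-[(1R,3R)-3-methyl-2-methylidene-3-(triethylsilyloxy)cyclopentyl]hept-6-en-3-one
Product: 16 (1R,3aR,6S,7R)-7-hydroxy-1,4,4,6-tetramethyl-1-(triethylsilyloxy)-2,3,3a,4,6,7-hexahydroazulen-5(1H)-one
Conditions: second-generation Hoveyda–Grubbs catalyst (added in portions), 1,4-benzoquinone (cat.), toluene (high dilution), 100 °C, argon sparge
Reagents that add atoms: none
Why: The catalyst initiates at the unhindered vinyl carbinol to give a ruthenium alkylidene, which adds intramolecularly across the exocyclic methylene through a ruthenacyclobutane and cycloreverts with loss of ethene, a ring-closing metathesis of a monosubstituted with a 1,1-disubstituted olefin to a trisubstituted cycloalkene, which is an established reaction type. Ring C is closed as a seven-membered ring by joining the inner vinyl carbon (future C8) to the sp2 carbon of ring D (future C8a), so that both olefin carbons end up inside the new ring. No stereocentre is created, and C1, C3a and C7 are spectators. The selectivity needed is cyclisation over cross-metathesis dimerisation at the vinyl end and over ruthenium hydride isomerisation of the allylic alcohol: the gem-dimethyl group and the adjacent placement of side chain and methylene on the cyclopentane fold the chain towards the olefin, high dilution with ethene removal disfavours dimers, and benzoquinone intercepts hydrides. The hydroxyl is left free on purpose, because an allylic hydroxyl speeds up loading of the catalyst and serves as directing group in step 10, and the small triethylsilyl group keeps the bulk beside the hindered olefin as low as the earlier steps allow.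

Step 10
Reactants: 16 (1R,3aR,6S,7R)-7-hydroxy-1,4,4,6-tetramethyl-1-(triethylsilyloxy)-2,3,3a,4,6,7-hexahydroazulen-5(1H)-one
Product: 17 (1R,3aR,6S,7R,8aR)-7-hydroxy-1,4,4,6-tetramethyl-1-(triethylsilyloxy)octahydroazulen-5(1H)-one
Conditions: [Ir(cod)(PCy3)(py)]PF6 (cat.), H2 (1 atm to 50 bar), CH2Cl2, rt
Reagents that add atoms: none
Why: Hydroxyl-directed homogeneous hydrogenation, in which the cationic iridium complex binds the allylic C7 hydroxyl, which lies on the same face as the C3a hydrogen, and should deliver H2 to that face of the trisubstituted olefin, setting C8a (R) and thus the cis C/D fusion.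

Step 11
Reactants: 17 (1R,3aR,6S,7R,8aR)-7-hydroxy-1,4,4,6-tetramethyl-1-(triethylsilyloxy)octahydroazulen-5(1H)-one
Product: 18 (1R,3aR,6S,7R,8aR)-1,4,4,6-tetramethyl-1,7-bis(triethylsilyloxy)octahydroazulen-5(1H)-one
Conditions: Et3SiOTf, 2,6-lutidine, CH2Cl2, −78 → 0 °C
Reagents that add atoms: triethylsilyl trifluoromethanesulfonate, CC[Si](CC)(CC)OS(=O)(=O)C(F)(F)F
Why: O-silylation with a silyl triflate and a hindered pyridine base is fast and mild enough to avoid retro-aldol cleavage of the β-hydroxy ketone, and it installs the same group as on ring D so that one final operation removes both.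

Step 12
Reactants: 18 (1R,3aR,6S,7R,8aR)-1,4,4,6-tetramethyl-1,7-bis(triethylsilyloxy)octahydroazulen-5(1H)-one
Product: 19 (1R,3aR,7R,8aR)-1,4,4,6-tetramethyl-1,7-bis(triethylsilyloxy)-1,2,3,3a,4,7,8,8a-octahydroazulen-5-yl trifluoromethanesulfonate
Conditions: KN(SiMe3)2, THF, −78 °C; PhNTf2, −78 → 0 °C
Reagents that add atoms: N-phenylbis(trifluoromethanesulfonimide), O=S(=O)(N(c1ccccc1)S(=O)(=O)C(F)(F)F)C(F)(F)F
Why: Enol triflate formation is regiochemically unambiguous because the other α-carbon is quaternary, and O-sulfonylation of the potassium enolate at low temperature, where β-elimination of the silyloxy group is slow, gives the tetrasubstituted enol triflate and erases the temporary C6 stereocentre.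

Step 13
Reactants: 20 geranyl bromide; 21 N-methoxy-N-methylacetamide
Product: 22 (4E)-N-methoxy-N,5,9-trimethyldeca-4,8-dienamide
Conditions: LiN(iPr)2, THF, −78 °C, 21; then 20, −78 → 0 °C
Reagents that add atoms: none
Why: Enolate alkylation of the Weinreb acetamide with a primary allylic bromide is an SN2 reaction that keeps the E olefin geometry.

Step 14
Reactants: 22 (4E)-N-methoxy-N,5,9-trimethyldeca-4,8-dienamide
Product: 23 3-[(2R,3R)-3-{2-[(2R)-3,3-dimethyloxiran-2-yl]ethyl}-3-methyloxiran-2-yl]-N-methoxy-N-methylpropanamide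
Conditions: D-fructose-derived Shi ketone (cat.), KHSO5 (as 2KHSO5·KHSO4·K2SO4), K2CO3, Bu4NHSO4, Na2B4O7/Na2EDTA buffer, MeCN/CH2(OMe)2, 0 °C
Reagents that add atoms: potassium peroxymonosulfate, [K+].[O-]S(=O)(=O)OO
Why: Shi asymmetric epoxidation, in which the chiral dioxirane attacks both electron-rich trisubstituted olefins through the spiro transition state and should give all three epoxide stereocentres in the R configuration under reagent control, which later become C3, C5a and C9a of rings A and B.

Step 15
Reactants: 23 3-[(2R,3R)-3-{2-[(2R)-3,3-dimethyloxiran-2-yl]ethyl}-3-methyloxiran-2-yl]-N-methoxy-N-methylpropanamide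
Product: 24 1-[(2R,3R)-3-{2-[(2R)-3,3-dimethyloxiran-2-yl]ethyl}-3-methyloxiran-2-yl]hex-5-en-3-one
Conditions: CH2=CHCH2MgBr, THF, −78 °C; cold aq. NH4Cl
Reagents that add atoms: allylmagnesium bromide, C=CC[Mg]Br
Why: Weinreb ketone synthesis, in which the chelated tetrahedral adduct prevents over-addition, the trisubstituted epoxides are inert to the Grignard reagent at −78 °C and a cold neutral quench keeps the olefin out of conjugation.

Step 16
Reactants: 24 1-[(2R,3R)-3-{2-[(2R)-3,3-dimethyloxiran-2-yl]ethyl}-3-methyloxiran-2-yl]hex-5-en-3-one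
Product: 25 tert-butyl({(3Z)-1-[(2R,3R)-3-{2-[(2R)-3,3-dimethyloxiran-2-yl]ethyl}-3-methyloxiran-2-yl]hexa-3,5-dien-3-yl}oxy)dimethylsilane
Conditions: KN(SiMe3)2, THF, −78 °C; tBuMe2SiCl, DMPU, −78 → 0 °C
Reagents that add atoms: tert-butyldimethylsilyl chloride, CC(C)(C)[Si](C)(C)Cl
Why: Silyl enol ether formation is regioselective because the CH2 between carbonyl and vinyl group is by far the most acidic site, so that deprotonation and O-silylation give the extended dienol ether with the Z enol geometry that avoids allylic strain, under basic conditions that leave the epoxides alone.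

Step 17
Reactants: 25 tert-butyl({(3Z)-1-[(2R,3R)-3-{2-[(2R)-3,3-dimethyloxiran-2-yl]ethyl}-3-methyloxiran-2-yl]hexa-3,5-dien-3-yl}oxy)dimethylsilane
Product: 26 (3R,5aR,6R,9aR)-3-(tert-butyldimethylsilyloxy)-6-ethenyl-2,2,5a-trimethyloctahydro-1-benzoxepin-7(2H)-one
Conditions: tBuMe2SiOTf (0.2 equiv), 2,6-di-tert-butyl-4-methylpyridine, CH2Cl2, −78 °C
Reagents that add atoms: none
Why: Silyl triflate-initiated oxa-/carbacyclisation cascade of a 1,5-diepoxide terminated by a silyl enol ether, in which the silylated terminal epoxide is opened at its tertiary carbon by the inner epoxide oxygen (7-endo), the epoxonium ion is opened with inversion at its tertiary carbon by the α-carbon of the dienol ether through a chair (a six- instead of an eight-membered ring, hence α and not γ attack) to give trans-fused rings A/B with an equatorial vinyl group at C6, and the silyl group released from the enol oxygen carries the chain.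

Step 18
Reactants: 26 (3R,5aR,6R,9aR)-3-(tert-butyldimethylsilyloxy)-6-ethenyl-2,2,5a-trimethyloctahydro-1-benzoxepin-7(2H)-one
Product: 27 (3R,5aR,6R,7S,9aR)-3-(tert-butyldimethylsilyloxy)-6-ethenyl-2,2,5a,7-tetramethyldecahydro-1-benzoxepin-7-ol
Conditions: CeCl3 (anhydrous), MeLi, THF, −78 °C
Reagents that add atoms: methyllithium, [Li]C
Why: 1,2-Addition of the weakly basic organocerium reagent avoids enolisation of the β,γ-unsaturated ketone and should come from the equatorial direction, because the axial path is blocked by the 1,3-diaxial angular methyl group, giving the axial tertiary alcohol (7S) cis to the vinyl group.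

Step 19
Reactants: 27 (3R,5aR,6R,7S,9aR)-3-(tert-butyldimethylsilyloxy)-6-ethenyl-2,2,5a,7-tetramethyldecahydro-1-benzoxepin-7-ol
Product: 28 (3R,5aR,6R,7S,9aR)-6-ethenyl-2,2,5a,7-tetramethyldecahydro-1-benzoxepine-3,7-diol
Conditions: Bu4NF, THF, 40 °C
Reagents that add atoms: none
Why: Fluoride-induced desilylation is driven by the strong Si–F bond, and nothing else in the molecule (tertiary alcohol, vinyl group, cyclic ether) responds to the reagent.

Step 20
Reactants: 28 (3R,5aR,6R,7S,9aR)-6-ethenyl-2,2,5a,7-tetramethyldecahydro-1-benzoxepine-3,7-diol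
Product: 29 (3R,5aR,6R,7S,9aR)-6-ethenyl-7-hydroxy-2,2,5a,7-tetramethyldecahydro-1-benzoxepin-3-yl acetate
Conditions: Ac2O, pyridine, DMAP (cat.), CH2Cl2, rt
Reagents that add atoms: acetic anhydride, CC(=O)OC(C)=O
Why: DMAP-catalysed acetylation discriminates reliably between the secondary alcohol and the axial tertiary alcohol, which stays free, so that the only acetate of the target is placed before any other secondary hydroxyl is present.

Step 21
Reactants: 29 (3R,5aR,6R,7S,9aR)-6-ethenyl-7-hydroxy-2,2,5a,7-tetramethyldecahydro-1-benzoxepin-3-yl acetate; 19 (1R,3aR,7R,8aR)-1,4,4,6-tetramethyl-1,7-bis(triethylsilyloxy)-1,2,3,3a,4,7,8,8a-octahydroazulen-5-yl trifluoromethanesulfonate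
Product: 31 bis(triethylsilyl) ether of the target at the C1 and C7 hydroxyls of rings C/D, via B-alkyl-9-BBN adduct 30 (not isolated)
Conditions: 9-BBN-H (excess), THF, rt; then 19, Pd(dppf)Cl2 (cat.), AsPh3, Cs2CO3, DMF/H2O, 50 °C
Reagents that add atoms: none
Why: B-alkyl Suzuki–Miyaura coupling, in which 9-BBN-H adds anti-Markovnikov to the only olefin and the borate formed with aqueous base transmetallates to the alkenylpalladium species arising from oxidative addition of zerovalent palladium into the C–OTf bond, forming the CH2–C5 bond without touching the acetate, the silyl ethers or any stereocentre.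

Step 22
Reactants: 31 bis(triethylsilyl) ether of the target
Product: 32 CNP0157376.1, (3R,5aR,6R,7S,9aR)-6-{2-[(1R,3aR,7R,8aR)-1,7-dihydroxy-1,4,4,6-tetramethyl-1,2,3,3a,4,7,8,8a-octahydroazulen-5-yl]ethyl}-7-hydroxy-2,2,5a,7-tetramethyldecahydro-1-benzoxepin-3-yl acetate
Conditions: HF·pyridine, pyridine, THF, 0 °C → rt
Reagents that add atoms: none
Why: Fluoride desilylation with pyridine-buffered HF should cleave both triethylsilyl ethers while sparing the acetate and avoiding ionisation of the allylic alcohol.

Compound list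
1 | (R)-dehydrolinalool | C#C[C@](C)(O)CCC=C(C)C | starting material
2 | (3R)-3,7-dimethyl-3-(triethylsilyloxy)oct-6-en-1-yne | C#C[C@](C)(O[Si](CC)(CC)CC)CCC=C(C)C | intermediate
3 | methyl (3R)-3,7-dimethyl-2-methylidene-3-(triethylsilyloxy)oct-6-enoate | C=C(C(=O)OC)[C@](C)(O[Si](CC)(CC)CC)CCC=C(C)C | intermediate
4 | methyl (5R)-5-methyl-5-(triethylsilyloxy)cyclopent-1-ene-1-carboxylate | COC(=O)C1=CCC[C@@]1(C)O[Si](CC)(CC)CC | intermediate
5 | [(5R)-5-methyl-5-(triethylsilyloxy)cyclopent-1-en-1-yl]methanol | OCC1=CCC[C@@]1(C)O[Si](CC)(CC)CC | intermediate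
6 | isobutyryl chloride | CC(C)C(Cl)=O | starting material
7 | [(5R)-5-methyl-5-(triethylsilyloxy)cyclopent-1-en-1-yl]methyl 2-methylpropanoate | CC(C)C(=O)OCC1=CCC[C@@]1(C)O[Si](CC)(CC)CC | intermediate
8 | trimethylsilyl ketene acetal of 7 | CC(C)=C(O[Si](C)(C)C)OCC1=CCC[C@@]1(C)O[Si](CC)(CC)CC | intermediate
9 | trimethylsilyl ester of 10 | C[Si](C)(C)OC(=O)C(C)(C)[C@@H]1CC[C@@](C)(O[Si](CC)(CC)CC)C1=C | intermediate
10 | 2-methyl-2-[(1R,3R)-3-methyl-2-methylidene-3-(triethylsilyloxy)cyclopentyl]propanoic acid | OC(=O)C(C)(C)[C@@H]1CC[C@@](C)(O[Si](CC)(CC)CC)C1=C | intermediate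
11 | 2-methyl-2-[(1R,3R)-3-methyl-2-methylidene-3-(triethylsilyloxy)cyclopentyl]pentan-3-one | CCC(=O)C(C)(C)[C@@H]1CC[C@@](C)(O[Si](CC)(CC)CC)C1=C | intermediate
12 | acrolein | C=CC=O | starting material
13 | Z-enol diisopinocampheylborinate of 11 | C/C=C(\OB([C@@H]2C[C@@H]3C[C@H]([C@H]2C)C3(C)C)[C@@H]4C[C@@H]5C[C@H]([C@H]4C)C5(C)C)C(C)(C)[C@@H]1CC[C@@](C)(O[Si](CC)(CC)CC)C1=C | intermediate
14 | diisopinocampheylboron aldolate of 15 | C=C[C@@H](OB([C@@H]2C[C@@H]3C[C@H]([C@H]2C)C3(C)C)[C@@H]4C[C@@H]5C[C@H]([C@H]4C)C5(C)C)[C@H](C)C(=O)C(C)(C)[C@@H]1CC[C@@](C)(O[Si](CC)(CC)CC)C1=C | intermediate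
15 | (4S,5R)-5-hydroxy-2,4-dimethyl-2-[(1R,3R)-3-methyl-2-methylidene-3-(triethylsilyloxy)cyclopentyl]hept-6-en-3-one (syn-aldol triene) | C=C[C@@H](O)[C@H](C)C(=O)C(C)(C)[C@@H]1CC[C@@](C)(O[Si](CC)(CC)CC)C1=C | intermediate
16 | (1R,3aR,6S,7R)-7-hydroxy-1,4,4,6-tetramethyl-1-(triethylsilyloxy)-2,3,3a,4,6,7-hexahydroazulen-5(1H)-one | O=C1[C@@H](C)[C@H](O)C=C2[C@@H](CC[C@@]2(C)O[Si](CC)(CC)CC)C1(C)C | intermediate
17 | (1R,3aR,6S,7R,8aR)-7-hydroxy-1,4,4,6-tetramethyl-1-(triethylsilyloxy)octahydroazulen-5(1H)-one (cis-fused) | O=C1[C@@H](C)[C@H](O)C[C@@H]2[C@@H](CC[C@@]2(C)O[Si](CC)(CC)CC)C1(C)C | intermediate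
18 | (1R,3aR,6S,7R,8aR)-1,4,4,6-tetramethyl-1,7-bis(triethylsilyloxy)octahydroazulen-5(1H)-one | O=C1[C@@H](C)[C@H](O[Si](CC)(CC)CC)C[C@@H]2[C@@H](CC[C@@]2(C)O[Si](CC)(CC)CC)C1(C)C | intermediate
19 | (1R,3aR,7R,8aR)-1,4,4,6-tetramethyl-1,7-bis(triethylsilyloxy)-1,2,3,3a,4,7,8,8a-octahydroazulen-5-yl trifluoromethanesulfonate | O=S(=O)(OC1=C(C)[C@H](O[Si](CC)(CC)CC)C[C@@H]2[C@@H](CC[C@@]2(C)O[Si](CC)(CC)CC)C1(C)C)C(F)(F)F | intermediate
20 | geranyl bromide | CC(C)=CCC/C(C)=C/CBr | starting material
21 | N-methoxy-N-methylacetamide | CC(=O)N(C)OC | starting material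
22 | (4E)-N-methoxy-N,5,9-trimethyldeca-4,8-dienamide | CC(C)=CCC/C(C)=C/CCC(=O)N(C)OC | intermediate
23 | 3-[(2R,3R)-3-{2-[(2R)-3,3-dimethyloxiran-2-yl]ethyl}-3-methyloxiran-2-yl]-N-methoxy-N-methylpropanamide | CC1(C)O[C@@H]1CC[C@@]2(C)O[C@@H]2CCC(=O)N(C)OC | intermediate
24 | 1-[(2R,3R)-3-{2-[(2R)-3,3-dimethyloxiran-2-yl]ethyl}-3-methyloxiran-2-yl]hex-5-en-3-one | CC1(C)O[C@@H]1CC[C@@]2(C)O[C@@H]2CCC(=O)CC=C | intermediate
25 | (3Z)-tert-butyldimethylsilyl dienol ether of 24 | CC1(C)O[C@@H]1CC[C@@]2(C)O[C@@H]2CC/C(O[Si](C)(C)C(C)(C)C)=C/C=C | intermediate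
26 | (3R,5aR,6R,9aR)-3-(tert-butyldimethylsilyloxy)-6-ethenyl-2,2,5a-trimethyloctahydro-1-benzoxepin-7(2H)-one | CC(C)(C)[Si](C)(C)O[C@@H]1CC[C@]2(C)[C@@H](C=C)C(=O)CC[C@H]2OC1(C)C | intermediate
27 | (3R,5aR,6R,7S,9aR)-3-(tert-butyldimethylsilyloxy)-6-ethenyl-2,2,5a,7-tetramethyldecahydro-1-benzoxepin-7-ol | CC(C)(C)[Si](C)(C)O[C@@H]1CC[C@]2(C)[C@@H](C=C)[C@@](C)(O)CC[C@H]2OC1(C)C | intermediate
28 | (3R,5aR,6R,7S,9aR)-6-ethenyl-2,2,5a,7-tetramethyldecahydro-1-benzoxepine-3,7-diol | O[C@@H]1CC[C@]2(C)[C@@H](C=C)[C@@](C)(O)CC[C@H]2OC1(C)C | intermediate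
29 | (3R,5aR,6R,7S,9aR)-6-ethenyl-7-hydroxy-2,2,5a,7-tetramethyldecahydro-1-benzoxepin-3-yl acetate | CC(=O)O[C@@H]1CC[C@]2(C)[C@@H](C=C)[C@@](C)(O)CC[C@H]2OC1(C)C | intermediate
30 | B-alkyl-9-BBN adduct of 29 | CC(=O)O[C@@H]1CC[C@]2(C)[C@@H](CCB3C4CCCC3CCC4)[C@@](C)(O)CC[C@H]2OC1(C)C | intermediate
31 | bis(triethylsilyl) ether of the target | CC(=O)O[C@@H]1CC[C@]2(C)[C@@H](CCC3=C(C)[C@H](O[Si](CC)(CC)CC)C[C@@H]4[C@@H](CC[C@@]4(C)O[Si](CC)(CC)CC)C3(C)C)[C@@](C)(O)CC[C@H]2OC1(C)C | intermediate
32 | CNP0157376.1 | CC(=O)O[C@@H]1CC[C@]2(C)[C@@H](CCC3=C(C)[C@H](O)C[C@@H]4[C@@H](CC[C@@]4(C)O)C3(C)C)[C@@](C)(O)CC[C@H]2OC1(C)C | target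

Total step count: 22. Longest linear sequence: 14 (steps 1–12, 21 and 22).

Steps most likely to fail

Step 9. The alkylidene formed at the vinyl end may not engage the methylene group, which is flanked by a fully substituted carbon and a branched methine. Dimerisation at the vinyl group, catalyst decay or migration of the allylic alcohol olefin could then take over. The fallback redesigns the substrate and sets out from 15. The tertiary silyl ether is cleaved first (HF·pyridine, THF) to give the diol triene F1, in which a free tertiary allylic hydroxyl stands beside the methylene in place of the bulky silyloxy group and can assist the metathesis. Ring closure of F1 with the same class of catalyst should give the bicyclic enone diol F2. Both hydroxyls of F2 lie on the face that must receive hydrogen, so [Ir(cod)(PCy3)(py)]PF6/H2 should give the cis-fused diol ketone F3. Double silylation with Et3SiOTf/2,6-lutidine comes back to the route at 18.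

Step 17. The activated epoxides may rearrange by hydride shift to ketones or be opened singly. The dienol ether may be hydrolysed or react through its remote terminus, and the vinyl group may drift into conjugation with the ketone. The fallback replaces the dienol ether by an allylsilane, the classical terminator of cationic cyclisations, and sets out from 23.
- iBu2AlH (−78 °C) should give the diepoxy aldehyde F4.
- CH2=CHMgBr, kept cold, should give the allylic alcohol F5. Both carbinol epimers serve, because this carbon is oxidised later.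
- Et3SiCl/imidazole should give the silyl ether F6.
- Cross-metathesis with allyltrimethylsilane (second-generation Grubbs catalyst) should give the E-allylsilane F7.
- With tBuMe2SiOTf (1 equiv) and the hindered pyridine, the same epoxonium cascade should end by attack of the allylsilane γ-carbon and loss of the Me3Si group. This creates the vinyl group directly in the bicyclic bis-silyl ether F8.
- Selective methanolysis of the triethylsilyl ether (pyridinium tosylate, MeOH) should give the secondary alcohol F9.
- Dess–Martin oxidation comes back to the route at 26.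

Step 21. Oxidative addition and transmetallation at a tetrasubstituted triflate next to a quaternary carbon may be slow. Protodeboronation of the alkylborane, hydrolysis of the triflate or loss of the acetate to the aqueous base could then compete. The fallback changes the nucleophile to zinc under base-free conditions and sets out from 29.
- Hydroboration with 9-BBN-H and oxidation with NaBO3 should give the primary alcohol F10.
- I2/PPh3/imidazole should give the primary iodide F11.
- Zinc insertion (Zn dust, LiCl, THF) should give the alkylzinc iodide F12, which is used at once.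
- Negishi coupling of F12 with 19 (Pd(OAc)2, SPhos, THF) comes back to the route at 31.

Further compounds
F1 | step 9 | diol triene, (4S,5R)-5-hydroxy-2-[(1R,3R)-3-hydroxy-3-methyl-2-methylidenecyclopentyl]-2,4-dimethylhept-6-en-3-one | C=C[C@@H](O)[C@H](C)C(=O)C(C)(C)[C@@H]1CC[C@@](C)(O)C1=C
F2 | step 9 | bicyclic enone diol, (1R,3aR,6S,7R)-1,7-dihydroxy-1,4,4,6-tetramethyl-2,3,3a,4,6,7-hexahydroazulen-5(1H)-one | O=C1[C@@H](C)[C@H](O)C=C2[C@@H](CC[C@@]2(C)O)C1(C)C
F3 | step 9 | cis-fused diol ketone, (1R,3aR,6S,7R,8aR)-1,7-dihydroxy-1,4,4,6-tetramethyloctahydroazulen-5(1H)-one | O=C1[C@@H](C)[C@H](O)C[C@@H]2[C@@H](CC[C@@]2(C)O)C1(C)C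
F4 | step 17 | diepoxy aldehyde, 3-[(2R,3R)-3-{2-[(2R)-3,3-dimethyloxiran-2-yl]ethyl}-3-methyloxiran-2-yl]propanal | CC1(C)O[C@@H]1CC[C@@]2(C)O[C@@H]2CCC=O
F5 | step 17 | allylic alcohol, 5-(diepoxyalkyl)pent-1-en-3-ol, both carbinol epimers | CC1(C)O[C@@H]1CC[C@@]2(C)O[C@@H]2CCC(O)C=C
F6 | step 17 | triethylsilyl ether of F5, both epimers | CC1(C)O[C@@H]1CC[C@@]2(C)O[C@@H]2CCC(O[Si](CC)(CC)CC)C=C
F7 | step 17 | E-allylsilane from F6, both epimers | CC1(C)O[C@@H]1CC[C@@]2(C)O[C@@H]2CCC(O[Si](CC)(CC)CC)/C=C/C[Si](C)(C)C
F8 | step 17 | bicyclic bis-silyl ether, 3-OTBS, 7-OTES, 6-ethenyl, both C7 epimers | CC(C)(C)[Si](C)(C)O[C@@H]1CC[C@]2(C)[C@@H](C=C)C(O[Si](CC)(CC)CC)CC[C@H]2OC1(C)C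
F9 | step 17 | bicyclic secondary alcohol, 3-OTBS, 7-OH, both C7 epimers | CC(C)(C)[Si](C)(C)O[C@@H]1CC[C@]2(C)[C@@H](C=C)C(O)CC[C@H]2OC1(C)C
F10 | step 21 | primary alcohol, 6-(2-hydroxyethyl) analogue of 29 | CC(=O)O[C@@H]1CC[C@]2(C)[C@@H](CCO)[C@@](C)(O)CC[C@H]2OC1(C)C
F11 | step 21 | primary iodide, 6-(2-iodoethyl) analogue of 29 | CC(=O)O[C@@H]1CC[C@]2(C)[C@@H](CCI)[C@@](C)(O)CC[C@H]2OC1(C)C
F12 | step 21 | alkylzinc iodide from F11 | CC(=O)O[C@@H]1CC[C@]2(C)[C@@H](CC[Zn]I)[C@@](C)(O)CC[C@H]2OC1(C)C
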